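Ring C is taken apart at two bonds, C3–C4 and C2–H. In the target, C4 is a ketone carbon bonded to C4a of ring A, while C2 carries one hydrogen, the ring B aryl group and O1, the ether oxygen on C8a. An ortho-formyl aryl 1-arylvinyl ether therefore already holds every atom of ring C. A single enantioselective, rhodium-catalysed endo hydroacylation should add the formyl C–H bond across the enol ether, making the C3–C4 bond, closing ring C and fixing C2 as S. The precursor is the hexasubstituted benzaldehyde 13: CHO flanked by OMe and by the 1-[4-(TBSO)phenyl]vinyloxy group, with the prenyl group and two further OMe groups already in place.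

Key step: step 9

Assumption: the sense of induction of the bisphosphine cannot be fixed on paper; it is to be established on the first run, and the enantiomer of DTBM-SEGPHOS chosen to favour the (S)-flavanone.

Design remark: the C5 oxygen stays a methyl ether (small, able to chelate rhodium) and the ring B oxygen a TBS ether (inert to Cp2TiMe2 and to cationic rhodium). The formyl group is masked only after aroylation, as the acyclic dimethyl acetal, which should be cleaved much faster than the enol ether.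

Step 1
Reactants: 1 3,4,5-trimethoxyphenol; 2 3-chloro-3-methylbut-1-yne
Product: 3 1,2,3-trimethoxy-5-[(2-methylbut-3-yn-2-yl)oxy]benzene
Conditions: DBU, CuCl2·2H2O (cat.), MeCN, 0 °C
Reagents that add atoms: none
Why: Copper-catalysed propargylic etherification of a phenol with a tertiary propargylic chloride (through a copper acetylide-derived electrophile) is a standard entry to aryl 1,1-dimethylpropargyl ethers, and the phenol offers a single nucleophilic OH.

Step 2
Reactants: 3 1,2,3-trimethoxy-5-[(2-methylbut-3-yn-2-yl)oxy]benzene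
Product: 5 3,4,5-trimethoxy-2-(3-methylbut-2-en-1-yl)phenol, via 1,2,3-trimethoxy-5-[(2-methylbut-3-en-2-yl)oxy]benzene 4 (not isolated)
Conditions: H2 (1 atm), Pd/CaCO3 poisoned with Pb(OAc)2, quinoline, EtOAc, rt; filter, evaporate; then PhNEt2, 130 °C
Reagents that add atoms: none
Why: Lindlar-type semihydrogenation should stop at the terminal alkene, and the aryl 1,1-dimethylallyl ether then undergoes an aromatic Claisen rearrangement ([3,3] shift) onto one of the two equivalent free ortho carbons, which after tautomerisation places the linear prenyl group next to the OH.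

Step 3
Reactants: 5 3,4,5-trimethoxy-2-(3-methylbut-2-en-1-yl)phenol
Product: 6 2-hydroxy-4,5,6-trimethoxy-3-(3-methylbut-2-en-1-yl)benzaldehyde
Conditions: MgCl2, Et3N, (CH2O)n, MeCN, reflux; then 1 M HCl, 0 °C
Reagents that add atoms: paraformaldehyde (as formaldehyde), C=O
Why: Magnesium-mediated ortho-formylation (Casnati–Skattebøl reaction) delivers formaldehyde from the magnesium phenoxide to the ortho carbon, here the only unsubstituted ring position, and a second formaldehyde oxidises the benzylic alkoxide by hydride transfer; the amine-buffered medium should leave the prenyl alkene alone.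

Step 4
Reactants: 7 4-hydroxybenzoic acid
Product: 8 tert-butyldimethylsilyl 4-[(tert-butyldimethylsilyl)oxy]benzoate
Conditions: TBSCl (2.3 equiv), imidazole, DMF, rt
Reagents that add atoms: tert-butyldimethylsilyl chloride (TBSCl), CC(C)(C)[Si](C)(C)Cl
Why: Standard silylation caps both the phenol and the carboxylic acid, and the silyl ester serves as the latent acid chloride for step 5.

Step 5
Reactants: 8 tert-butyldimethylsilyl 4-[(tert-butyldimethylsilyl)oxy]benzoate; 6 2-hydroxy-4,5,6-trimethoxy-3-(3-methylbut-2-en-1-yl)benzaldehyde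
Product: 10 2-formyl-3,4,5-trimethoxy-6-(3-methylbut-2-en-1-yl)phenyl 4-[(tert-butyldimethylsilyl)oxy]benzoate, via 4-[(tert-butyldimethylsilyl)oxy]benzoyl chloride 9 (not isolated)
Conditions: 8, (COCl)2, DMF (cat.), CH2Cl2, 0 °C → rt, evaporate; then 6, Et3N, DMAP (cat.), CH2Cl2, 0 °C → rt
Reagents that add atoms: none
Why: Oxalyl chloride with catalytic DMF converts a silyl ester into the acid chloride under neutral conditions that keep the aryl silyl ether, and DMAP-catalysed O-acylation (nucleophilic acyl substitution) of the hydrogen-bonded phenol then gives the aryl ester.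

Step 6
Reactants: 10 2-formyl-3,4,5-trimethoxy-6-(3-methylbut-2-en-1-yl)phenyl 4-[(tert-butyldimethylsilyl)oxy]benzoate
Product: 11 2-(dimethoxymethyl)-3,4,5-trimethoxy-6-(3-methylbut-2-en-1-yl)phenyl 4-[(tert-butyldimethylsilyl)oxy]benzoate
Conditions: HC(OMe)3, MeOH, p-TsOH·H2O (2 mol%), rt; then Et3N
Reagents that add atoms: trimethyl orthoformate, COC(OC)OC; methanol, CO
Why: Acid-catalysed acetalisation, driven by the orthoformate as water scavenger, masks the aldehyde, which would otherwise be methylenated before the ester in step 7, while the aryl ester and aryl silyl ether tolerate catalytic acid in MeOH at rt.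

Step 7
Reactants: 11 2-(dimethoxymethyl)-3,4,5-trimethoxy-6-(3-methylbut-2-en-1-yl)phenyl 4-[(tert-butyldimethylsilyl)oxy]benzoate
Product: 12 tert-butyl(4-{1-[2-(dimethoxymethyl)-3,4,5-trimethoxy-6-(3-methylbut-2-en-1-yl)phenoxy]ethenyl}phenoxy)dimethylsilane
Conditions: Cp2TiMe2 (2.5 equiv), PhMe–THF, 70 °C, dark; hexane, filter through basic Al2O3
Reagents that add atoms: bis(cyclopentadienyl)dimethyltitanium (Cp2TiMe2), C[Ti](C)(C1C=CC=C1)C1C=CC=C1
Why: Petasis methylenation, in which Cp2TiMe2 loses methane on warming to give Cp2Ti=CH2, converts the aryl ester carbonyl into the 1-aryloxy-1-arylethene through an oxatitanacyclobutane under non-acidic conditions that the acetal, the silyl ether and the trisubstituted alkene tolerate.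

Step 8
Reactants: 12 tert-butyl(4-{1-[2-(dimethoxymethyl)-3,4,5-trimethoxy-6-(3-methylbut-2-en-1-yl)phenoxy]ethenyl}phenoxy)dimethylsilane
Product: 13 2-({1-[4-(tert-butyldimethylsilyloxy)phenyl]ethenyl}oxy)-4,5,6-trimethoxy-3-(3-methylbut-2-en-1-yl)benzaldehyde
Conditions: PPTS (5 mol%), acetone–H2O (20:1), 0 °C → rt; NaHCO3 quench; Et3N-deactivated SiO2
Reagents that add atoms: water, O
Why: Specific acid-catalysed acetal hydrolysis should be selective because the oxocarbenium ion of this acetal is stabilised by two ortho oxygens and a para methoxy group, so cleavage should be far faster than carbon protonation of the aryl enol ether under pyridinium catalysis.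

Step 9
Reactants: 13 2-({1-[4-(tert-butyldimethylsilyloxy)phenyl]ethenyl}oxy)-4,5,6-trimethoxy-3-(3-methylbut-2-en-1-yl)benzaldehyde
Product: 14 (2S)-2-{4-[(tert-butyldimethylsilyl)oxy]phenyl}-5,6,7-trimethoxy-8-(3-methylbut-2-en-1-yl)-2,3-dihydro-4H-chromen-4-one
Conditions: [Rh(cod)Cl]2 (2.5 mol%), DTBM-SEGPHOS (5.5 mol%, the antipode that furnishes (2S)-14), NaB[3,5-(CF3)2C6H3]4 (5 mol%), 1,4-dioxane, 60–80 °C, Ar
Reagents that add atoms: none
Why: Proposed new method: cationic monovalent rhodium should add oxidatively into the formyl C–H bond of 13, the acyl rhodium hydride (trivalent rhodium) should insert the enol ether with hydride going to the aryl- and oxygen-bearing carbon (C2) and rhodium to the CH2 terminus, and C–C reductive elimination from the seven-membered acyl–alkyl rhodacycle should then form C3–C4. The closest known reaction type is the rhodium-catalysed enantioselective endo hydroacylation of ortho-(2-substituted allyl)benzaldehydes to 3-substituted 1-tetralones; here O1 takes the place of the benzylic CH2, which also removes any chance of alkene isomerisation. Ring C is closed in the 6-endo-trig mode, the acyl carbon bonding to the terminal alkene carbon. The C2 stereocentre is set under catalyst control, the chiral pocket of the bisphosphine selecting the alkene face that receives the hydride. The step needs endo over exo selectivity, which the 1,1-disubstitution should secure (the exo path requires a tertiary, oxygen-bearing alkyl rhodium and would give a 2-aryl-2-methylbenzofuran-3-one), helped by the enol ether polarisation that matches hydride to C2 and metal to C3. Decarbonylation should be held back by chelation of rhodium between the acyl group and the flanking C5 methoxy or O1 oxygen, and the prenyl alkene is trisubstituted and out of reach of the acyl rhodium centre.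

Step 10
Reactants: 14 (2S)-2-{4-[(tert-butyldimethylsilyl)oxy]phenyl}-5,6,7-trimethoxy-8-(3-methylbut-2-en-1-yl)-2,3-dihydro-4H-chromen-4-one
Product: 15 (2S)-2-{4-[(tert-butyldimethylsilyl)oxy]phenyl}-5-hydroxy-6,7-dimethoxy-8-(3-methylbut-2-en-1-yl)-2,3-dihydro-4H-chromen-4-one
Conditions: BCl3 (1.5 equiv, 1 M in CH2Cl2), CH2Cl2, −78 → 0 °C; cold aq. NaHCO3
Reagents that add atoms: none
Why: Chelation-controlled ether cleavage, in which BCl3 bridges the C4 carbonyl and the peri C5 methoxy oxygen in a six-membered chelate and chloride removes only that methyl group, should leave the C6 and C7 methyl ethers, the aryl silyl ether and, at low temperature with no free phenol beside it, the prenyl alkene intact; the aryloxyboron chelate is hydrolysed on work-up and C2 is not involved.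

Step 11
Reactants: 15 (2S)-2-{4-[(tert-butyldimethylsilyl)oxy]phenyl}-5-hydroxy-6,7-dimethoxy-8-(3-methylbut-2-en-1-yl)-2,3-dihydro-4H-chromen-4-one
Product: 16 (2S)-5-hydroxy-2-(4-hydroxyphenyl)-6,7-dimethoxy-8-(3-methylbut-2-en-1-yl)-2,3-dihydro-4H-chromen-4-one
Conditions: TBAF, AcOH (1:1), THF, 0 °C
Reagents that add atoms: none
Why: Fluoride-mediated desilylation of the aryl silyl ether, buffered with AcOH so that no phenoxide or enolate forms that could open ring C by a retro-oxa-Michael reaction and racemise C2.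

Compound list
1 | 3,4,5-trimethoxyphenol | COc1cc(O)cc(OC)c1OC | starting material
2 | 3-chloro-3-methylbut-1-yne | CC(C)(Cl)C#C | starting material
3 | 1,2,3-trimethoxy-5-[(2-methylbut-3-yn-2-yl)oxy]benzene | COc1cc(OC(C)(C)C#C)cc(OC)c1OC | intermediate
4 | 1,2,3-trimethoxy-5-[(2-methylbut-3-en-2-yl)oxy]benzene | COc1cc(OC(C)(C)C=C)cc(OC)c1OC | intermediate
5 | 3,4,5-trimethoxy-2-(3-methylbut-2-en-1-yl)phenol | COc1cc(O)c(CC=C(C)C)c(OC)c1OC | intermediate
6 | 2-hydroxy-4,5,6-trimethoxy-3-(3-methylbut-2-en-1-yl)benzaldehyde | COc1c(OC)c(C=O)c(O)c(CC=C(C)C)c1OC | intermediate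
7 | 4-hydroxybenzoic acid | O=C(O)c1ccc(O)cc1 | starting material
8 | tert-butyldimethylsilyl 4-[(tert-butyldimethylsilyl)oxy]benzoate | CC(C)(C)[Si](C)(C)OC(=O)c1ccc(O[Si](C)(C)C(C)(C)C)cc1 | intermediate
9 | 4-[(tert-butyldimethylsilyl)oxy]benzoyl chloride | CC(C)(C)[Si](C)(C)Oc1ccc(C(=O)Cl)cc1 | intermediate
10 | 2-formyl-3,4,5-trimethoxy-6-(3-methylbut-2-en-1-yl)phenyl 4-[(tert-butyldimethylsilyl)oxy]benzoate | COc1c(OC)c(C=O)c(OC(=O)c2ccc(O[Si](C)(C)C(C)(C)C)cc2)c(CC=C(C)C)c1OC | intermediate
11 | 2-(dimethoxymethyl)-3,4,5-trimethoxy-6-(3-methylbut-2-en-1-yl)phenyl 4-[(tert-butyldimethylsilyl)oxy]benzoate | COc1c(OC)c(C(OC)OC)c(OC(=O)c2ccc(O[Si](C)(C)C(C)(C)C)cc2)c(CC=C(C)C)c1OC | intermediate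
12 | tert-butyl(4-{1-[2-(dimethoxymethyl)-3,4,5-trimethoxy-6-(3-methylbut-2-en-1-yl)phenoxy]ethenyl}phenoxy)dimethylsilane | COc1c(OC)c(C(OC)OC)c(OC(=C)c2ccc(O[Si](C)(C)C(C)(C)C)cc2)c(CC=C(C)C)c1OC | intermediate
13 | 2-({1-[4-(tert-butyldimethylsilyloxy)phenyl]ethenyl}oxy)-4,5,6-trimethoxy-3-(3-methylbut-2-en-1-yl)benzaldehyde | COc1c(OC)c(C=O)c(OC(=C)c2ccc(O[Si](C)(C)C(C)(C)C)cc2)c(CC=C(C)C)c1OC | intermediate
14 | (2S)-2-{4-[(tert-butyldimethylsilyl)oxy]phenyl}-5,6,7-trimethoxy-8-(3-methylbut-2-en-1-yl)-2,3-dihydro-4H-chromen-4-one | COc1c(OC)c2c(c(CC=C(C)C)c1OC)O[C@H](c1ccc(O[Si](C)(C)C(C)(C)C)cc1)CC2=O | intermediate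
15 | (2S)-2-{4-[(tert-butyldimethylsilyl)oxy]phenyl}-5-hydroxy-6,7-dimethoxy-8-(3-methylbut-2-en-1-yl)-2,3-dihydro-4H-chromen-4-one | COc1c(O)c2c(c(CC=C(C)C)c1OC)O[C@H](c1ccc(O[Si](C)(C)C(C)(C)C)cc1)CC2=O | intermediate
16 | (2S)-5-hydroxy-2-(4-hydroxyphenyl)-6,7-dimethoxy-8-(3-methylbut-2-en-1-yl)-2,3-dihydro-4H-chromen-4-one | COc1c(O)c2c(c(CC=C(C)C)c1OC)O[C@H](c1ccc(O)cc1)CC2=O | target

Total step count: 11. Longest linear sequence: 10 steps (steps 1–3 and 5–11, from 1 to 16); step 4 is a one-step side branch.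

Steps most likely to fail

1. Step 9 (the proposed new method). What may go wrong: decarbonylation of the acyl rhodium hydride, insertion in the exo sense, or poor facial discrimination in the hydride transfer. The fallback uses known chemistry, sets out from 6 and comes back at 14. Addition of MeMgBr (THF, 0 °C) to 6 should give 1-[2-hydroxy-4,5,6-trimethoxy-3-(3-methylbut-2-en-1-yl)phenyl]ethan-1-ol F1, and MnO2 (CH2Cl2, rt) should oxidise it to 1-[2-hydroxy-4,5,6-trimethoxy-3-(3-methylbut-2-en-1-yl)phenyl]ethan-1-one F2. Condensation with Me2NCH(OMe)2 (PhMe, 90 °C) should give (E)-3-(dimethylamino)-1-[2-hydroxy-4,5,6-trimethoxy-3-(3-methylbut-2-en-1-yl)phenyl]prop-2-en-1-one F3, which AcOH (60 °C) should close to 5,6,7-trimethoxy-8-(3-methylbut-2-en-1-yl)-4H-chromen-4-one F4. Catalytic asymmetric conjugate addition of commercial 4-[(tert-butyldimethylsilyl)oxy]phenylboronic acid to this chromone should then deliver 14 (Pd(OCOCF3)2, a tert-butyl pyridine–oxazoline ligand, NH4PF6, H2O, ClCH2CH2Cl, 60 °C). This is a known way from chromones to 2-arylchroman-4-ones, and the ligand antipode would be chosen for S.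

2. Step 8. What may go wrong: carbon protonation and hydrolysis of the enol ether in competition with acetal cleavage. The fallback sets out from 5, comes back at 13 and needs neither a masked aldehyde nor acid. Bromination of 5 at its only free ring position (NBS, i-Pr2NH cat., CH2Cl2, −78 °C) should give 2-bromo-3,4,5-trimethoxy-6-(3-methylbut-2-en-1-yl)phenol F5. Acylation with 9 as in step 5 should give 2-bromo-3,4,5-trimethoxy-6-(3-methylbut-2-en-1-yl)phenyl 4-[(tert-butyldimethylsilyl)oxy]benzoate F6. Petasis methylenation (Cp2TiMe2, PhMe, 70 °C) should then give {4-[1-(2-bromo-3,4,5-trimethoxy-6-(3-methylbut-2-en-1-yl)phenoxy)ethenyl]phenoxy}(tert-butyl)dimethylsilane F7. Bromine–lithium exchange (t-BuLi, 2 equiv, THF, −78 °C) and trapping with DMF should give 13 after a neutral work-up.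

3. Step 10. What may go wrong: Lewis acid ionisation of the C2–O1 bond with loss of enantiopurity, partial loss of the silyl group, or HCl addition to the prenyl alkene. The fallback sets out from 10 and comes back at 15; the methyl group is exchanged for a MOM group before any stereocentre exists. BCl3 (CH2Cl2, −78 °C), now chelated between the formyl group and its neighbouring methoxy group, should give 2-formyl-3-hydroxy-4,5-dimethoxy-6-(3-methylbut-2-en-1-yl)phenyl 4-[(tert-butyldimethylsilyl)oxy]benzoate F8. MOMCl and i-Pr2NEt (CH2Cl2) should give 2-formyl-4,5-dimethoxy-3-(methoxymethoxy)-6-(3-methylbut-2-en-1-yl)phenyl 4-[(tert-butyldimethylsilyl)oxy]benzoate F9. The conditions of steps 6 to 9 (PPTS in place of p-TsOH in the acetalisation) should then give in turn the dimethyl acetal F10, the enol ether acetal F11, the aldehyde F12 and the (2S)-5-(methoxymethoxy)flavanone F13. The peri MOM ether, the most labile acetal once it sits next to the C4 carbonyl, should come off with 1 M HCl in MeOH–THF at rt to give 15, which continues through step 11.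

Further compounds
F1 | step 9 | 1-[2-hydroxy-4,5,6-trimethoxy-3-(3-methylbut-2-en-1-yl)phenyl]ethan-1-ol (racemic) | COc1c(OC)c(C(C)O)c(O)c(CC=C(C)C)c1OC
F2 | step 9 | 1-[2-hydroxy-4,5,6-trimethoxy-3-(3-methylbut-2-en-1-yl)phenyl]ethan-1-one | COc1c(OC)c(C(C)=O)c(O)c(CC=C(C)C)c1OC
F3 | step 9 | (E)-3-(dimethylamino)-1-[2-hydroxy-4,5,6-trimethoxy-3-(3-methylbut-2-en-1-yl)phenyl]prop-2-en-1-one | COc1c(OC)c(C(=O)/C=C/N(C)C)c(O)c(CC=C(C)C)c1OC
F4 | step 9 | 5,6,7-trimethoxy-8-(3-methylbut-2-en-1-yl)-4H-chromen-4-one | COc1c(OC)c2c(=O)ccoc2c(CC=C(C)C)c1OC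
F5 | step 8 | 2-bromo-3,4,5-trimethoxy-6-(3-methylbut-2-en-1-yl)phenol | COc1c(Br)c(O)c(CC=C(C)C)c(OC)c1OC
F6 | step 8 | 2-bromo-3,4,5-trimethoxy-6-(3-methylbut-2-en-1-yl)phenyl 4-[(tert-butyldimethylsilyl)oxy]benzoate | COc1c(Br)c(OC(=O)c2ccc(O[Si](C)(C)C(C)(C)C)cc2)c(CC=C(C)C)c(OC)c1OC
F7 | step 8 | {4-[1-(2-bromo-3,4,5-trimethoxy-6-(3-methylbut-2-en-1-yl)phenoxy)ethenyl]phenoxy}(tert-butyl)dimethylsilane | COc1c(Br)c(OC(=C)c2ccc(O[Si](C)(C)C(C)(C)C)cc2)c(CC=C(C)C)c(OC)c1OC
F8 | step 10 | 2-formyl-3-hydroxy-4,5-dimethoxy-6-(3-methylbut-2-en-1-yl)phenyl 4-[(tert-butyldimethylsilyl)oxy]benzoate | COc1c(O)c(C=O)c(OC(=O)c2ccc(O[Si](C)(C)C(C)(C)C)cc2)c(CC=C(C)C)c1OC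
F9 | step 10 | 2-formyl-4,5-dimethoxy-3-(methoxymethoxy)-6-(3-methylbut-2-en-1-yl)phenyl 4-[(tert-butyldimethylsilyl)oxy]benzoate | COc1c(OCOC)c(C=O)c(OC(=O)c2ccc(O[Si](C)(C)C(C)(C)C)cc2)c(CC=C(C)C)c1OC
F10 | step 10 | 2-(dimethoxymethyl)-4,5-dimethoxy-3-(methoxymethoxy)-6-(3-methylbut-2-en-1-yl)phenyl 4-[(tert-butyldimethylsilyl)oxy]benzoate | COc1c(OCOC)c(C(OC)OC)c(OC(=O)c2ccc(O[Si](C)(C)C(C)(C)C)cc2)c(CC=C(C)C)c1OC
F11 | step 10 | tert-butyl(4-{1-[2-(dimethoxymethyl)-4,5-dimethoxy-3-(methoxymethoxy)-6-(3-methylbut-2-en-1-yl)phenoxy]ethenyl}phenoxy)dimethylsilane | COc1c(OCOC)c(C(OC)OC)c(OC(=C)c2ccc(O[Si](C)(C)C(C)(C)C)cc2)c(CC=C(C)C)c1OC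
F12 | step 10 | 2-({1-[4-(tert-butyldimethylsilyloxy)phenyl]ethenyl}oxy)-4,5-dimethoxy-6-(methoxymethoxy)-3-(3-methylbut-2-en-1-yl)benzaldehyde | COc1c(OCOC)c(C=O)c(OC(=C)c2ccc(O[Si](C)(C)C(C)(C)C)cc2)c(CC=C(C)C)c1OC
F13 | step 10 | (2S)-2-{4-[(tert-butyldimethylsilyl)oxy]phenyl}-6,7-dimethoxy-5-(methoxymethoxy)-8-(3-methylbut-2-en-1-yl)-2,3-dihydro-4H-chromen-4-one | COc1c(OCOC)c2c(c(CC=C(C)C)c1OC)O[C@H](c1ccc(O[Si](C)(C)C(C)(C)C)cc1)CC2=O
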